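The 14-membered carbocycle is disconnected at C10–C11, the CH2–CH2 unit that sits next to the C9 ketone (ring numbered from the isopropyl-bearing C1; epoxide C3–C4, ketones C9 and C14). Ring-closing metathesis forms this bond as an (E)-enone alkene and closes the ring in one operation; the extra unsaturation is then removed by conjugate reduction. The precursor is an acyclic epoxy trienone carrying a vinyl ketone at C9 and a vinyl group on C12, the only two monosubstituted alkenes, with the C8 hydroxymethyl as TBS ether and the C13 hydroxyl as TES ether. It is assembled from a nerol-derived epoxy aldehyde and a glyoxylate-derived isobutyl ketone.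

Key step: step 18

Remark 1: all locants (C1–C14) in the names below follow the ring numbering of the target given above.
Remark 2: C5–C6 is a second unsubstituted CH2–CH2 unit of the ring; C10–C11 is singled out because it alone is flanked by a ketone.
Remark 3: the C13 hydroxyl is carried as a triethylsilyl ether, not a tert-butyldimethylsilyl ether, so that this hindered α-keto carbinol can be unveiled together with the primary TBS ether under buffered HF·pyridine.
Remark 4: ethyl glyoxylate is assumed to be used as freshly cracked, distilled monomer.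

Step 1
Reactants: 1 nerol [(2Z)-3,7-dimethylocta-2,6-dien-1-ol]
Product: 2 (2S,3R)-2,3-epoxynerol {[(2S,3R)-3-methyl-3-(4-methylpent-3-en-1-yl)oxiran-2-yl]methanol}
Conditions: Ti(Oi-Pr)4 (cat.), L-(+)-diethyl tartrate (cat.), t-BuOOH, 4 Å MS, CH2Cl2, −20 °C
Reagents that add atoms: tert-butyl hydroperoxide, CC(C)(C)OO
Why: Sharpless asymmetric epoxidation, in which the titanium–L-tartrate complex delivers oxygen to one face of the (Z)-allylic alcohol and so sets both epoxide carbons (C3 S, C4 R of the target), the cis relationship following from the nerol geometry.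

Step 2
Reactants: 2 (2S,3R)-2,3-epoxynerol
Product: 3 pivalate of 2 {[(2S,3R)-3-methyl-3-(4-methylpent-3-en-1-yl)oxiran-2-yl]methyl 2,2-dimethylpropanoate}
Conditions: PivCl, pyridine, DMAP (cat.), CH2Cl2, 0 °C → rt
Reagents that add atoms: pivaloyl chloride, CC(C)(C)C(Cl)=O
Why: DMAP-catalysed acylation masks the primary alcohol as an ester that should survive ozone, ylide, aqueous carbonate and borohydride and can later be removed beside a silyl ether.

Step 3
Reactants: 3 pivalate of 2
Product: 5 aldehyde [(2S,3R)-3-methyl-3-(3-oxopropyl)oxiran-2-yl]methyl pivalate, via ozonide 4 (not isolated)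
Conditions: O3, CH2Cl2, −78 °C; then PPh3, −78 °C → rt
Reagents that add atoms: ozone, [O-][O+]=O
Why: Ozonolysis of the only alkene (electron-rich, trisubstituted) gives the ozonide, which triphenylphosphine reduces to the C7 aldehyde and acetone, while epoxide and ester are inert.

Step 4
Reactants: 5 aldehyde
Product: 6 (E)-enal {[(2S,3R)-3-methyl-3-[(3E)-5-oxopent-3-en-1-yl]oxiran-2-yl]methyl pivalate}
Conditions: Ph3P=CHCHO, toluene, 80 °C
Reagents that add atoms: (triphenylphosphoranylidene)acetaldehyde, O=CC=P(c1ccccc1)(c1ccccc1)c1ccccc1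
Why: Wittig olefination with the stabilised formylmethylene ylide should give the (E)-enal and adds C8 and the future hydroxymethyl carbon.

Step 5
Reactants: 6 (E)-enal
Product: 7 (Z)-2-iodoenal {[(2S,3R)-3-[(3Z)-4-iodo-5-oxopent-3-en-1-yl]-3-methyloxiran-2-yl]methyl pivalate}
Conditions: I2, K2CO3, DMAP (cat.), THF/H2O (1:1), rt
Reagents that add atoms: iodine, II
Why: Baylis–Hillman-type α-iodination (DMAP conjugate addition, iodination of the enolate, elimination) should give the (Z)-2-iodoenal, with the chain cis to iodine and trans to the formyl group, which is the geometry required at C7=C8.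

Step 6
Reactants: 7 (Z)-2-iodoenal
Product: 8 (Z)-2-iodoallylic alcohol {[(2S,3R)-3-[(3Z)-5-hydroxy-4-iodopent-3-en-1-yl]-3-methyloxiran-2-yl]methyl pivalate}
Conditions: NaBH4, CeCl3·7H2O, MeOH, −40 °C
Reagents that add atoms: none
Why: Luche 1,2-reduction of the aldehyde, which at low temperature should leave pivalate, epoxide and vinyl iodide untouched.

Step 7
Reactants: 8 (Z)-2-iodoallylic alcohol
Product: 9 TBS ether of 8 {[(2S,3R)-3-[(3Z)-5-(tert-butyldimethylsilyloxy)-4-iodopent-3-en-1-yl]-3-methyloxiran-2-yl]methyl pivalate}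
Conditions: TBSCl, imidazole, DMF, 0 °C → rt
Reagents that add atoms: tert-butyldimethylsilyl chloride, CC(C)(C)[Si](C)(C)Cl
Why: Imidazole-promoted silylation of the primary allylic alcohol installs the protecting group of the C8 hydroxymethyl that lasts to the final step.

Step 8
Reactants: 9 TBS ether of 8
Product: 10 epoxy alcohol {[(2S,3R)-3-[(3Z)-5-(tert-butyldimethylsilyloxy)-4-iodopent-3-en-1-yl]-3-methyloxiran-2-yl]methanol}
Conditions: DIBAL-H, CH2Cl2, −78 °C; Rochelle salt work-up
Reagents that add atoms: none
Why: Reductive cleavage of the pivalate by DIBAL-H at −78 °C should free the epoxy alcohol without affecting silyl ether, vinyl iodide or epoxide.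

Step 9
Reactants: 10 epoxy alcohol
Product: 11 epoxy aldehyde {(2R,3R)-3-[(3Z)-5-(tert-butyldimethylsilyloxy)-4-iodopent-3-en-1-yl]-3-methyloxirane-2-carbaldehyde}
Conditions: Dess–Martin periodinane, NaHCO3, CH2Cl2, 0 °C → rt
Reagents that add atoms: none
Why: Dess–Martin oxidation under bicarbonate buffering should give the epoxy aldehyde (C2) without epoxide opening; the descriptor at the formyl-bearing carbon changes only because of CIP priorities.

Step 10
Reactants: 12 ethyl glyoxylate
Product: 13 ethyl (2S,3R)-2-hydroxy-3-methylpent-4-enoate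
Conditions: cis-2-butene, KOt-Bu, n-BuLi, THF, −78 → −45 °C; (−)-Ipc2BOMe, −78 °C; BF3·OEt2; then 12, −78 °C; aq NaOAc, 30% H2O2, 0 °C → rt
Reagents that add atoms: (Z)-crotyldiisopinocampheylborane from (+)-α-pinene (formed in the flask), C/C=C\CB([C@@H]1C[C@@H]2C[C@H]([C@H]1C)C2(C)C)[C@@H]1C[C@@H]2C[C@H]([C@H]1C)C2(C)C
Why: Brown crotylboration through a closed chair transition state, in which the (Z)-crotyl unit gives the syn C12/C13 relationship and the isopinocampheyl groups direct attack to the si face of the aldehyde, should give the (2S,3R) hydroxy ester.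

Step 11
Reactants: 13 ethyl (2S,3R)-2-hydroxy-3-methylpent-4-enoate
Product: 14 ethyl (2S,3R)-3-methyl-2-(triethylsilyloxy)pent-4-enoate
Conditions: TESCl, imidazole, DMF, 0 °C → rt
Reagents that add atoms: chlorotriethylsilane, CC[Si](Cl)(CC)CC
Why: Standard silylation of the secondary α-hydroxy ester protects the future C13 hydroxyl with a group that is stable to base and organometallics but labile to buffered fluoride.

Step 12
Reactants: 14 ethyl (2S,3R)-3-methyl-2-(triethylsilyloxy)pent-4-enoate
Product: 15 Weinreb amide (2S,3R)-N-methoxy-N,3-dimethyl-2-(triethylsilyloxy)pent-4-enamide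
Conditions: MeNH(OMe)·HCl, i-PrMgCl, THF, −20 → 0 °C
Reagents that add atoms: N,O-dimethylhydroxylamine hydrochloride, CNOC.Cl
Why: Weinreb amide formation by the chloromagnesium amide at low temperature should proceed without epimerisation of the α-silyloxy centre.

Step 13
Reactants: 15 Weinreb amide; 16 isobutylmagnesium bromide
Product: 17 isobutyl ketone (3R,4S)-3,7-dimethyl-4-(triethylsilyloxy)oct-1-en-5-one
Conditions: THF, 0 °C; aq NH4Cl
Reagents that add atoms: none
Why: Grignard addition to the Weinreb amide stops at the chelated tetrahedral intermediate, which collapses to the ketone only on work-up.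

Step 14
Reactants: 17 isobutyl ketone; 11 epoxy aldehyde
Product: 19 aldol adduct (β-hydroxy ketone C14=O/C2–OH; C1 and C2 mixed), via lithium enolate 18 (not isolated)
Conditions: LDA, THF, −78 °C; then 11, −78 °C; AcOH quench
Reagents that add atoms: none
Why: Kinetic deprotonation by LDA occurs at the less hindered isobutyl CH2 and not at the silyloxy-bearing methine, and the lithium enolate undergoes aldol addition to the aldehyde; the two new centres are mixed but are removed in the next step.

Step 15
Reactants: 19 aldol adduct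
Product: 21 acyclic (1E)-enone vinyl iodide, via mesylate 20 (not isolated)
Conditions: MsCl, Et3N, CH2Cl2, 0 °C; then DBU, 0 °C → rt
Reagents that add atoms: methanesulfonyl chloride, CS(=O)(=O)Cl (its atoms are in intermediate 20 only and are lost again)
Why: Mesylation followed by DBU-promoted E1cB elimination through the enolate should converge both aldol diastereomers on the conjugated (E)-enone, in which the C14 carbonyl is trans to the C3 epoxide carbon.

Step 16
Reactants: 21 acyclic (1E)-enone vinyl iodide; 22 acrolein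
Product: 23 dienol (C9 bis-allylic alcohol, both C9 epimers)
Conditions: CrCl2 (excess), NiCl2 (cat.), DMSO, rt
Reagents that add atoms: none
Why: Nozaki–Hiyama–Kishi coupling, in which nickel inserts into the alkenyl iodide with retention and the alkenylchromium(III) adds 1,2 to the aldehyde only, should tolerate ketone, enone, epoxide and silyl ethers; the C9 configuration is irrelevant.

Step 17
Reactants: 23 dienol
Product: 24 RCM precursor (acyclic epoxy trienone with C9 vinyl ketone and C12 vinyl group)
Conditions: Dess–Martin periodinane, NaHCO3, CH2Cl2, 0 °C; used without delay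
Reagents that add atoms: none
Why: Dess–Martin oxidation of the bis-allylic alcohol under buffered conditions should give the cross-conjugated vinyl ketone without touching the epoxide or silyl ethers.

Step 18
Reactants: 24 RCM precursor
Product: 25 macrocyclic dienone (10,11-didehydro bis-silyl ether of the target)
Conditions: Grubbs II (10 mol %), 1,4-benzoquinone (20 mol %), CH2Cl2 (1 mM), 40 °C
Reagents that add atoms: none
Why: The ruthenium benzylidene initiates at the electron-neutral monosubstituted C11 alkene, and the resulting alkylidene undergoes intramolecular [2+2] cycloaddition with the C9 vinyl ketone and cycloreversion, forming C10=C11 and expelling ethylene. The closest known reaction type is macrocyclic enone ring-closing metathesis of a vinyl ketone with a terminal alkene. The 14-membered carbocycle is closed head-to-tail with the new alkene endocyclic, under high dilution so that cyclization outruns oligomerization, and the two rigid enone units and the cis-epoxide restrict the chain. No stereocentre is formed; the (E) geometry of C10=C11 should follow from thermodynamic control in the reversible metathesis of the conjugated enone, and it is erased in step 19 in any case. The step needs site selectivity, which the substrate secures because the C9 vinyl and C12 vinyl groups are the only monosubstituted alkenes, whereas C1=C2 and C7=C8 are trisubstituted and electron-poor and the epoxide and silyl ethers are inert to the carbene. Loss of volatile ethylene drives the closure.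

Step 19
Reactants: 25 macrocyclic dienone
Product: 26 bis-silyl ether of the target
Conditions: [(Ph3P)CuH]6 (0.5 equiv), H2O (10 equiv), degassed benzene, rt
Reagents that add atoms: none
Why: Conjugate reduction with Stryker's reagent should deliver hydride to C11 of the α-unsubstituted disubstituted enone much faster than to the α-substituted trisubstituted enones C7=C8 and C1=C2, and water protonates the copper enolate before it can react further.

Step 20
Reactants: 26 bis-silyl ether of the target
Product: 27 target (CNP0251075.1)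
Conditions: HF·pyridine, pyridine, THF, 0 °C → rt
Reagents that add atoms: none
Why: Fluoride-mediated desilylation under pyridine buffering should cleave the primary TBS and the secondary TES ether as silyl fluorides under nearly neutral conditions that spare the trisubstituted epoxide, both enones and the α-ketol.

Compound list
1 | nerol, (2Z)-3,7-dimethylocta-2,6-dien-1-ol | CC(C)=CCC/C(C)=C\CO | starting material
2 | (2S,3R)-2,3-epoxynerol, [(2S,3R)-3-methyl-3-(4-methylpent-3-en-1-yl)oxiran-2-yl]methanol | OC[C@@H]1O[C@]1(C)CCC=C(C)C | intermediate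
3 | [(2S,3R)-3-methyl-3-(4-methylpent-3-en-1-yl)oxiran-2-yl]methyl pivalate | CC(C)(C)C(=O)OC[C@@H]1O[C@]1(C)CCC=C(C)C | intermediate
4 | ozonide (3,3-dimethyl-1,2,4-trioxolane) of 3 | CC(C)(C)C(=O)OC[C@@H]1O[C@]1(C)CCC2OOC(C)(C)O2 | intermediate (not isolated)
5 | [(2S,3R)-3-methyl-3-(3-oxopropyl)oxiran-2-yl]methyl pivalate | CC(C)(C)C(=O)OC[C@@H]1O[C@]1(C)CCC=O | intermediate
6 | [(2S,3R)-3-methyl-3-[(3E)-5-oxopent-3-en-1-yl]oxiran-2-yl]methyl pivalate | CC(C)(C)C(=O)OC[C@@H]1O[C@]1(C)CC/C=C/C=O | intermediate
7 | [(2S,3R)-3-[(3Z)-4-iodo-5-oxopent-3-en-1-yl]-3-methyloxiran-2-yl]methyl pivalate | CC(C)(C)C(=O)OC[C@@H]1O[C@]1(C)CC/C=C(\I)C=O | intermediate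
8 | [(2S,3R)-3-[(3Z)-5-hydroxy-4-iodopent-3-en-1-yl]-3-methyloxiran-2-yl]methyl pivalate | CC(C)(C)C(=O)OC[C@@H]1O[C@]1(C)CC/C=C(\I)CO | intermediate
9 | [(2S,3R)-3-[(3Z)-5-(tert-butyldimethylsilyloxy)-4-iodopent-3-en-1-yl]-3-methyloxiran-2-yl]methyl pivalate | CC(C)(C)C(=O)OC[C@@H]1O[C@]1(C)CC/C=C(\I)CO[Si](C)(C)C(C)(C)C | intermediate
10 | [(2S,3R)-3-[(3Z)-5-(tert-butyldimethylsilyloxy)-4-iodopent-3-en-1-yl]-3-methyloxiran-2-yl]methanol | OC[C@@H]1O[C@]1(C)CC/C=C(\I)CO[Si](C)(C)C(C)(C)C | intermediate
11 | (2R,3R)-3-[(3Z)-5-(tert-butyldimethylsilyloxy)-4-iodopent-3-en-1-yl]-3-methyloxirane-2-carbaldehyde | O=C[C@@H]1O[C@]1(C)CC/C=C(\I)CO[Si](C)(C)C(C)(C)C | intermediate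
12 | ethyl glyoxylate | CCOC(=O)C=O | starting material
13 | ethyl (2S,3R)-2-hydroxy-3-methylpent-4-enoate | C=C[C@@H](C)[C@H](O)C(=O)OCC | intermediate
14 | ethyl (2S,3R)-3-methyl-2-(triethylsilyloxy)pent-4-enoate | C=C[C@@H](C)[C@H](O[Si](CC)(CC)CC)C(=O)OCC | intermediate
15 | (2S,3R)-N-methoxy-N,3-dimethyl-2-(triethylsilyloxy)pent-4-enamide | C=C[C@@H](C)[C@H](O[Si](CC)(CC)CC)C(=O)N(C)OC | intermediate
16 | isobutylmagnesium bromide | CC(C)C[Mg]Br | starting material
17 | (3R,4S)-3,7-dimethyl-4-(triethylsilyloxy)oct-1-en-5-one | C=C[C@@H](C)[C@H](O[Si](CC)(CC)CC)C(=O)CC(C)C | intermediate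
18 | lithium enolate of 17 (C14–O–Li, C14=C1) | C=C[C@@H](C)[C@H](O[Si](CC)(CC)CC)C(O[Li])=CC(C)C | intermediate (not isolated)
19 | aldol adduct CH2=CH–C12H(CH3)–C13H(OTES)–C14(=O)–C1H(i-Pr)–C2H(OH)–[C3H–O–C4(CH3)]–C5H2–C6H2–C7H=C8(I)–CH2OTBS; (3S,4R,7Z,12R,13S), C1 and C2 mixed | C=C[C@@H](C)[C@H](O[Si](CC)(CC)CC)C(=O)C(C(C)C)C(O)[C@@H]1O[C@]1(C)CC/C=C(\I)CO[Si](C)(C)C(C)(C)C | intermediate
20 | C2 methanesulfonate of 19 | C=C[C@@H](C)[C@H](O[Si](CC)(CC)CC)C(=O)C(C(C)C)C(OS(C)(=O)=O)[C@@H]1O[C@]1(C)CC/C=C(\I)CO[Si](C)(C)C(C)(C)C | intermediate (not isolated)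
21 | enone CH2=CH–C12H(CH3)–C13H(OTES)–C14(=O)–C1(i-Pr)=C2H–[C3H–O–C4(CH3)]–C5H2–C6H2–C7H=C8(I)–CH2OTBS; (1E,3S,4R,7Z,12R,13S) | C=C[C@@H](C)[C@H](O[Si](CC)(CC)CC)C(=O)/C(C(C)C)=C/[C@@H]1O[C@]1(C)CC/C=C(\I)CO[Si](C)(C)C(C)(C)C | intermediate
22 | acrolein | C=CC=O | starting material
23 | dienol: 21 with iodine replaced by C9H(OH)–CH=CH2; (1E,3S,4R,7Z,12R,13S), C9 epimers | C=C[C@@H](C)[C@H](O[Si](CC)(CC)CC)C(=O)/C(C(C)C)=C/[C@@H]1O[C@]1(C)CC/C=C(/CO[Si](C)(C)C(C)(C)C)C(O)C=C | intermediate
24 | RCM precursor: acyclic epoxy trienone with C9 vinyl ketone, C12 vinyl group, C8–CH2OTBS, C13–OTES; (1E,3S,4R,7Z,12R,13S) | C=C[C@@H](C)[C@H](O[Si](CC)(CC)CC)C(=O)/C(C(C)C)=C/[C@@H]1O[C@]1(C)CC/C=C(/CO[Si](C)(C)C(C)(C)C)C(=O)C=C | intermediate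
25 | (1E,3S,4R,7Z,10E,12R,13S)-8-[(tert-butyldimethylsilyloxy)methyl]-3,4-epoxy-4,12-dimethyl-1-(propan-2-yl)-13-(triethylsilyloxy)cyclotetradeca-1,7,10-triene-9,14-dione | CC(C)/C1=C\[C@@H]2O[C@]2(C)CC/C=C(/CO[Si](C)(C)C(C)(C)C)C(=O)/C=C/[C@@H](C)[C@H](O[Si](CC)(CC)CC)C1=O | intermediate
26 | (1E,3S,4R,7Z,12R,13S)-8-[(tert-butyldimethylsilyloxy)methyl]-3,4-epoxy-4,12-dimethyl-1-(propan-2-yl)-13-(triethylsilyloxy)cyclotetradeca-1,7-diene-9,14-dione | CC(C)/C1=C\[C@@H]2O[C@]2(C)CC/C=C(/CO[Si](C)(C)C(C)(C)C)C(=O)CC[C@@H](C)[C@H](O[Si](CC)(CC)CC)C1=O | intermediate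
27 | (1E,3S,4R,7Z,12R,13S)-3,4-epoxy-13-hydroxy-8-(hydroxymethyl)-4,12-dimethyl-1-(propan-2-yl)cyclotetradeca-1,7-diene-9,14-dione | CC(C)/C1=C\[C@@H]2O[C@]2(C)CC/C=C(/CO)C(=O)CC[C@@H](C)[C@H](O)C1=O | target

Total step count: 20.
Longest linear sequence: 16 steps (nerol to 27: steps 1–9 and 14–20); the ketone branch (steps 10–13) joins at step 14.

Steps most likely to fail

1. Step 18 (ring-closing metathesis). What may go wrong: intermolecular metathesis (oligomerization) or decomposition of the cross-conjugated vinyl ketone may outrun cyclization, and the ruthenium alkylidene may be arrested by chelation to the C9 carbonyl. Fallback, setting out from 21 and coming back at 26: the ring is closed at C8–C9 instead. Linear-selective rhodium-catalysed hydroformylation of the terminal alkene of 21 (Rh(acac)(CO)2, BIPHEPHOS, CO/H2, toluene, 60 °C) should give the C9 aldehyde F1, in which C10–C11 is already saturated. Intramolecular Nozaki–Hiyama–Kishi coupling of the C8 alkenyl iodide with this aldehyde (CrCl2, cat. NiCl2, DMSO/THF, high dilution) should close the 14-membered ring to the macrocyclic C9 carbinol F2. Dess–Martin oxidation of F2 gives 26, so steps 16–19 are replaced.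

2. Step 19 (conjugate reduction). What may go wrong: loss of site selectivity in hydride delivery (attack at C7 of the same ketone followed by β-elimination of the silyloxy group, or attack at C2), transannular aldol addition of the copper enolate to the C14 ketone, or over-reduction of a carbonyl. Fallback, setting out from 23 and coming back at 26: the ring is closed one oxidation level lower and the alkene is isomerized, not reduced. Ring-closing metathesis of dienol 23 (Grubbs II, CH2Cl2, 1 mM, 40 °C) should give the macrocyclic bis-allylic alcohol F3. Redox isomerization of this allylic alcohol (H2-activated [Ir(cod)(PCy3)(py)]PF6, THF, rt) proceeds by metal hydride insertion into the less hindered disubstituted C10=C11 alkene and β-hydride elimination to the enol. This should give 26 directly, with no hydride nucleophile and no metal enolate involved.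

3. Step 15 (dehydration). What may go wrong: incomplete E/Z control in the E1cB elimination next to the isopropyl group, and base-mediated epimerization at C13. Fallback, setting out from 15 (with 11) and coming back at 21: the C1=C2 bond is made by olefination. Addition of lithiated diethyl (2-methylpropyl)phosphonate (n-BuLi, THF, −78 °C) to Weinreb amide 15 should give the α-isopropyl β-ketophosphonate F4. Horner–Wadsworth–Emmons reaction of F4 with aldehyde 11 (Ba(OH)2, wet THF, rt) should give the (E)-enone 21 without a β-hydroxy ketone, a sulfonate or an amidine base, replacing steps 13–15.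

Further compounds
F1 | step 18 | C9 aldehyde from hydroformylation of 21 (OHC–C10H2–C11H2–C12; otherwise as 21) | O=CCC[C@@H](C)[C@H](O[Si](CC)(CC)CC)C(=O)/C(C(C)C)=C/[C@@H]1O[C@]1(C)CC/C=C(\I)CO[Si](C)(C)C(C)(C)C
F2 | step 18 | macrocyclic C9 carbinol with saturated C10–C11 (9-hydroxy analogue of 26, C9 epimers) | CC(C)/C1=C\[C@@H]2O[C@]2(C)CC/C=C(/CO[Si](C)(C)C(C)(C)C)C(O)CC[C@@H](C)[C@H](O[Si](CC)(CC)CC)C1=O
F3 | step 19 | macrocyclic bis-allylic C9 carbinol with (E)-C10=C11 (9-hydroxy analogue of 25, C9 epimers) | CC(C)/C1=C\[C@@H]2O[C@]2(C)CC/C=C(/CO[Si](C)(C)C(C)(C)C)C(O)/C=C/[C@@H](C)[C@H](O[Si](CC)(CC)CC)C1=O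
F4 | step 15 | diethyl [(5S,6R)-2,6-dimethyl-4-oxo-5-(triethylsilyloxy)oct-7-en-3-yl]phosphonate (β-ketophosphonate, C1 epimers) | C=C[C@@H](C)[C@H](O[Si](CC)(CC)CC)C(=O)C(C(C)C)P(=O)(OCC)OCC
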